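Time in these four flasks is best counted in half-lives of Z, not in minutes.

| flask | Z | remark | time |
|---|---|---|---|
| beta | 0.18 M | run made earlier |  |
| gamma | 1.8 M | run made earlier |  |
| Sunday's | 0.60 M |  | 8.0 min |
| Tuesday's | 0.40 M |  | 8.0 min |
| Friday's | 0.12 M |  | 8.0 min |
| Monday's | 1.5 M |  | 8.0 min |

| run | time / min | G / % | Z / % |
|---|---|---|---|
| beta | 0.333 | 3.6 | 97.0 |
| beta | 0.667 | 7.3 | 92.5 |
| beta | 1.50 | 15.6 | 84.8 |
| beta | 4.00 | 30.8 | 65.1 |
| gamma | 0.333 | 26.2 | 70.7 |
| gamma | 0.667 | 41.9 | 54.3 |
| gamma | 1.50 | 58.5 | 32.5 |
| gamma | 4.00 | 64.7 | 13.9 |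

(scatter of a reading: 1 percentage point)

1. the flasks by amount of G, in percent of the Z charged, highest first, at 8.0 min (Sunday's / Tuesday's / Friday's / Monday's)
2. the same order at 1.0 h (Sunday's / Tuesday's / Friday's / Monday's)
3. the amount of G, in percent of the Z charged of the flask you put first, at 8.0 min
4. the amount of G, in percent of the Z charged of the flask you put last, at 8.0 min

- a species is counted by the Z in it: one G counts as two

Gamma, charged ten times as strongly as beta, passes beta's 65.1% of Z at 4.00 min somewhere between 0.333 min and 0.667 min. So the half-life goes as one over the charge, the mark of a second-order step in which two Z make one G.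

Gamma's first reading gives the gamma half-life, the time Z needs to halve at 1.8 M: 0.804 min. You scale it by charge, and the count for each flask here is its time divided by that scaled half-life. While Z goes by this step, the share left is one over one plus the count.

At 8.0 min the counts are 0.664 for Friday's, 2.21 for Tuesday's, 3.32 for Sunday's and 8.30 for Monday's.

Gamma's G reads 58.5% at count 1.87 and 64.7% at 4.98, so it flattens, while 21.4% of gamma's charge is by then missing from the balance. You therefore rank the flasks by count and put Monday's near 64.7%. Friday's count lies between the counts of beta's last reading and gamma's second, so you read its G across them, near 36.3%.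

At 1.0 h the counts run from 4.98 for Friday's, level with gamma's last reading, to 62.3 for Monday's. If the loss goes on at the expense of G, you expect the order to turn round.

The forecast says Monday's > Sunday's > Tuesday's > Friday's at 8.0 min, with Monday's at 64.5% and Friday's at 37.6%, and Friday's > Tuesday's > Sunday's > Monday's at 1.0 h, holding that “All runs then follow one curve”.

The flasks give Monday's > Sunday's > Tuesday's > Friday's, with Monday's at 66.5% and Friday's at 37.8%, and at 1.0 h Friday's > Tuesday's > Sunday's > Monday's.

    Z + G → D (k = 0.00185 M⁻¹ s⁻¹)
    2 Z → G (k = 0.00572 M⁻¹ s⁻¹)

In Friday's at 8.00 min, the half-life of G by the reaction of Z + G to D, 87 min, is longer than the 8.0 min run. Read at 15 min, Friday's counts 1.24, which gives Z 44.6%, and that reading of Friday's held 43.6% of Z.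

The readings are calculated for substances that don't exist, noise included.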